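Assumption: compound 15 has no stereocentre and no stereogenic double bond, so the achiral compound itself meets the request for a single enantiomer. The side chain of the SMILES is read as unbranched icosyl (C20H41; C27H46O4).

Ring numbering of 15, used for all precursors: C1 (C=O next to C–OH), C2 (C–OH), C3 (C–icosyl), C4 (C=O), C5 (C–OMe), C6 (C–H). C1′ is the first chain carbon.

## The problem

Irisoquin D (15) is a monocyclic 1,4-benzoquinone in which five of the six ring carbons are substituted: C1 (C=O), C2 (OH), C3 (n-icosyl), C4 (C=O), C5 (OMe), C6 (H). With no stereocentre, the whole difficulty is constitutional. The oxygens at C2 and C5 are electronically almost alike, yet one must end free and the other methylated. A C20 chain without any handle must also sit at C3, between two oxygen-bearing carbons.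

No cheap arene or quinone has this unsymmetrical pattern. The symmetrical 1,2,4,5-tetraoxygenated building blocks force a late choice between like groups. The C3–C1′ bond is awkward in the arene manifold, because the ring carbon is flanked on both sides and the chain partner is an unactivated primary halide.

The hydroxyquinone is a vinylogous acid, the C5 methoxy group is an exchangeable vinylogous ester, and the quinone is sensitive to nucleophiles and reductants. The quinone should therefore appear late and see few reagents. The waxy chain also limits solubility in cold polar media.

The feature that opens the plan is the run C1–C2–C3–C4 (C=O, C–O, C–alkyl, C=O). With C1 joined to C4, it is atom for atom a 3-alkyl-4-alkoxycyclobutene-1,2-dione. The remainder, C5(OMe)=C6H, is a two-carbon methyl enol ether. The six-membered ring is thus a squarate ring with a C2 unit inserted into its C1–C4 bond.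

## Retrosynthesis

**15 ⇒ 14 (O–alkyl bond at C2).** No skeletal bond is cut; the free C2–OH is traced back to the isopropyl ether 14. The two vinylogous oxygens then differ in how they can be cleaved (secondary alkyl, SN1-like; methyl, SN2 only), not merely in their neighbours. The isopropyl group costs no step, because it is one of the two ester groups of commercial squarate 2 and rides through the route. The forward reaction must remove a secondary alkyl group from a quinone vinylogous ester and leave the C5 methyl vinylogous ester alone.

**14 ⇒ 10 (key disconnection: C4–C5 cut, C1–C4 drawn).**
- 14 is the oxidised form of hydroquinone 13. The keto tautomer 12 of 13 is opened at C4–C5 to dienylketene 11, and joining C1 to C4 in 11 gives cyclobutenone 10.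
- The neighbouring choice puts C5/C6 in the small ring and C2/C3 in the side arm. It would need a semisquarate plus a trisubstituted alkenyl-metal that carries both the chain and an oxygen.
- Only the chosen pairing places three oxygenated carbons and the alkyl-bearing carbon in a four-membered ring that can be bought at the right oxidation level.
- 10 is an isomer of 13 but much easier to reach. Each substituent enters by carbonyl addition to a ring whose two carbonyls are electronically different, so no arene substitution chemistry is needed.
- The forward reaction needs strain-driven 4π opening with the alkenyl arm turning inward, then 6π closure.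

**10 ⇒ 5 + 9 (C1–C6).**
- The carbinol carbon of 10 is C1, which is flanked by C2–OiPr. In dione 5 this is the carbonyl that is not part of the vinylogous ester O–C2=C3–C4=O, hence the more electrophilic one. The natural regiochemistry of addition is therefore the required one.
- It follows that the carbanion carbon becomes C6 (H) and its neighbour becomes C5 (OMe), so the nucleophile must be the β-methoxyvinyl anion 9.
- An α-lithiated enol ether would put the methoxy group on C6. Correcting that would need an inverted order of additions and an extra protection.
- The acetylide F3 would give alkynyl carbinol F4, whose thermolysis needs no oxidant. Its enynylketene closes through a diradical, however, and that closure can turn 5-exo when the alkyne terminus carries a radical-stabilising alkoxy group. The alkenyl series has only the six-membered closure.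
- 5 and 9 are a C4 ring and a C2 fragment. The forward reaction must be a clean 1,2-addition at low temperature.

**5 ⇒ 2 + 3 (C3–C1′).** The chain–ring bond is made while C3 is still a squarate carbonyl carbon. It forms by polarity-matched addition of Grignard reagent 3 (from bromide 1) to 2. Acid-induced loss of propan-2-ol from carbinol 4 then transposes the oxygen pattern. Compared with an SN2 reaction of a hindered aryl-metal on 1, the roles are reversed: the chain is the nucleophile and the ring an unhindered, activated electrophile. Both precursors are commercial. The forward reaction must stop at monoaddition.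

**9 ⇒ 8 ⇒ 6.** The C–Li bond is traced to the C–Br bond of the Z bromide 8. The Z geometry is essential, because only with lithium and methoxy cis is anti β-elimination blocked. 8 comes from methyl vinyl ether 6 by bromination to 7 and dehydrobromination, so the C5–OMe bond of the target is bought ready-made.

## Roads not taken

**Alternative 1:** (the obvious route) cut C3–C1′ at the arene level.
- Forward: 1,2,4,5-tetramethoxybenzene A1 is lithiated and alkylated with 1 to give 3-icosyl-1,2,4,5-tetramethoxybenzene A2. Oxidative demethylation with CAN gives 3-icosyl-2,5-dimethoxy-1,4-benzoquinone A3, and one methyl group is then removed.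
- Weaknesses: the route has three steps, one fewer than the chosen longest linear sequence. Its C–C bond forming step is an SN2 reaction of a doubly flanked aryllithium on an unactivated C20 bromide, with elimination and exchange as competitors. The decisive O-differentiation is left to the last step, where two methyl vinylogous esters differ only in their neighbour.
- Chosen plan: the two oxygens are never chemically equivalent, and the chain is attached by carbonyl addition.

**Alternative 2:** cut the same C3–C1′ bond at the quinone level with reversed roles.
- Forward: 2,5-dihydroxy-1,4-benzoquinone A4 acts as a carbon nucleophile towards icosanal A5. Knoevenagel condensation gives a quinone methide, which is reduced in situ by a dihydropyridine hydride donor. This gives 2,5-dihydroxy-3-icosyl-1,4-benzoquinone A6, which is then mono-O-methylated in acidic methanol.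
- Weaknesses: this is the shortest route on paper. A4 has two equivalent nucleophilic CH positions, however, and A6 keeps one of them, so dialkylation is built in. The quinone methide can also be intercepted by a second molecule of A4. The last step must again choose between two vinylogous acids.
- Chosen plan: it spends two more steps and removes every choice between like groups.

**Alternative 3:** cut the C2–O and C4–O bonds (biomimetic oxidation of an alkylresorcinol).
- Forward: 3-icosyl-5-methoxyphenol A7 is oxidised para to the hydroxyl group (Fremy's salt) to 2-icosyl-6-methoxy-1,4-benzoquinone A8. Nucleophilic epoxidation of the alkyl-bearing double bond gives epoxide A9, and acid opening installs the C2 hydroxyl group.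
- Weaknesses: A7 is not an article of commerce. It needs an olefination, a hydrogenation and a mono-demethylation of a symmetrical resorcinol diether, which is again a statistical choice. The sequence therefore runs to about six or seven steps, with two separate oxidations on the sensitive quinone.
- Chosen plan: all four oxygens are bought with the two building blocks, and only one mild oxidation is needed.

Key step: step 4

## Steps

Step 1
Reactants: 1 1-bromoicosane; 2 diisopropyl squarate (3,4-diisopropoxycyclobut-3-ene-1,2-dione)
Product: 5 3-icosyl-4-isopropoxycyclobut-3-ene-1,2-dione, via icosylmagnesium bromide 3 (not isolated), via tertiary carbinol 4 (not isolated)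
Conditions: Mg, I2 (cat.), THF, 50 °C; then 2, THF, −78 → −30 °C; 1 M HCl quench; then conc. HCl (cat.), CH2Cl2, rt
Reagents that add atoms: magnesium, [Mg] (enters intermediate 3 only and leaves no atom in 5)
Why: 1,2-addition of a Grignard reagent to a dialkyl squarate should stop at the monoadduct, because the alkoxide formed deactivates the remaining vinylogous ester carbonyl. Acid then ionises the tertiary carbinol of 4 to an alkoxy-stabilised cyclobutenyl cation that is hydrolysed with loss of propan-2-ol, which is the standard squarate to 3-alkyl-4-alkoxycyclobutenedione sequence. No stereocentre remains in 5.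

Step 2
Reactants: 6 methyl vinyl ether
Product: 8 (Z)-1-bromo-2-methoxyethene, via 1,2-dibromo-1-methoxyethane 7 (not isolated)
Conditions: Br2, CH2Cl2, −78 °C; then PhNEt2, 95 °C, fractional distillation
Reagents that add atoms: bromine, BrBr
Why: Electrophilic bromination of the enol ether gives the α-bromo ether 7, whose activated C–Br bond ionises and loses the proton next to the second bromine (amine-induced dehydrobromination). The cis effect of 1,2-diheteroatom-substituted alkenes should favour the Z isomer, as in the well-known ethyl series, and distillation removes residual E isomer.

Step 3
Reactants: 8 (Z)-1-bromo-2-methoxyethene; 5 3-icosyl-4-isopropoxycyclobut-3-ene-1,2-dione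
Product: 10 4-hydroxy-2-icosyl-3-isopropoxy-4-[(Z)-2-methoxyethenyl]cyclobut-2-en-1-one (racemic), via (Z)-2-methoxyvinyllithium 9 (not isolated)
Conditions: 8, n-BuLi, Et2O, −78 °C; then 5, THF, −78 → −50 °C; H2O quench at low temperature, base-washed glassware, deactivated silica
Reagents that add atoms: n-butyllithium, [Li]CCCC (its lithium enters intermediate 9 only and leaves no atom in 10)
Why: Bromine–lithium exchange with retention gives 9, in which cis lithium and methoxy block anti β-elimination and allow O–Li chelation. 9 should add 1,2 to the carbonyl of 5 next to C–OiPr, because the other carbonyl is the vinylogous ester carbonyl and less electrophilic, which is the usual regiochemistry of 3-alkoxy-4-alkylcyclobutenediones. The carbinol centre forms racemic and is erased in step 4.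

Step 4
Reactants: 10 4-hydroxy-2-icosyl-3-isopropoxy-4-[(Z)-2-methoxyethenyl]cyclobut-2-en-1-one
Product: 14 3-icosyl-2-isopropoxy-5-methoxy-1,4-benzoquinone, via dienylketene 11 (not isolated), via cyclohexadienone 12 (not isolated), via hydroquinone 13 (not isolated)
Conditions: toluene (degassed, dilute, acid-free), 110 °C; then Ag2O, rt
Reagents that add atoms: none
Why: Heating should break the bond between the carbinol carbon (C1) and the carbonyl carbon (C4) of the strained cyclobutenone by conrotatory 4π electrocyclic opening, and the release of ring strain drives formation of dienylketene 11. The only selectivity needed here is torquoselectivity, which the free hydroxyl group on the sp3 carbon secures: as a donor it rotates outward, so the methoxyvinyl arm turns inward towards the ketene carbon. 11 then closes the six-membered carbocycle by disrotatory 6π electrocyclisation, forming the C4–C5 bond between the ketene carbon and the CH(OMe) terminus to give 12. The C5 stereocentre of 12 is transient and needs no control, since enolisation of its doubly activated C–H gives the aromatic hydroquinone 13. Regiochemistry is not decided in this step, because it is already written into 10: C4 keeps C3–icosyl as neighbour and C1 keeps C2–OiPr. Ag2O then oxidises the electron-rich 13 to 14 under neutral conditions that spare both vinylogous esters. The closest known reaction type is the thermal Moore-type ring expansion of 4-alkenyl- and 4-aryl-4-hydroxycyclobutenones to hydroquinones and quinones. Dilution and exclusion of acid keep the ketene from intermolecular trapping and the enol ether from hydrolysis.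

Step 5
Reactants: 14 3-icosyl-2-isopropoxy-5-methoxy-1,4-benzoquinone
Product: 15 irisoquin D (2-hydroxy-3-icosyl-5-methoxy-1,4-benzoquinone)
Conditions: BCl3, CH2Cl2, −78 → −20 °C; then H2O
Reagents that add atoms: none
Why: In this Lewis-acid ether dealkylation, BCl3 binds the C1 carbonyl and C2 ether oxygens, and the secondary isopropyl group should leave through an SN1-like transition state much faster than chloride can remove the methyl group by SN2. The C2 alkoxy group is also twisted out of conjugation by the icosyl chain and is therefore the more basic oxygen. Hydrolysis of the boron chelate gives 15.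

## Compound list

1 | 1-bromoicosane | CCCCCCCCCCCCCCCCCCCCBr | starting material
2 | diisopropyl squarate (3,4-diisopropoxycyclobut-3-ene-1,2-dione) | CC(C)OC1=C(OC(C)C)C(=O)C1=O | starting material
3 | icosylmagnesium bromide | CCCCCCCCCCCCCCCCCCCC[Mg]Br | intermediate
4 | 4-hydroxy-4-icosyl-2,3-diisopropoxycyclobut-2-en-1-one (racemic) | CCCCCCCCCCCCCCCCCCCCC1(O)C(OC(C)C)=C(OC(C)C)C1=O | intermediate
5 | 3-icosyl-4-isopropoxycyclobut-3-ene-1,2-dione | CCCCCCCCCCCCCCCCCCCCC1=C(OC(C)C)C(=O)C1=O | intermediate
6 | methyl vinyl ether | COC=C | starting material
7 | 1,2-dibromo-1-methoxyethane (racemic) | COC(Br)CBr | intermediate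
8 | (Z)-1-bromo-2-methoxyethene | CO/C=C\Br | intermediate
9 | (Z)-2-methoxyvinyllithium | CO/C=C\[Li] | intermediate
10 | 4-hydroxy-2-icosyl-3-isopropoxy-4-[(Z)-2-methoxyethenyl]cyclobut-2-en-1-one (racemic) | CCCCCCCCCCCCCCCCCCCCC1=C(OC(C)C)C(O)(/C=C\OC)C1=O | intermediate
11 | (3Z,5Z)-4-hydroxy-2-icosyl-3-isopropoxy-6-methoxyhexa-1,3,5-trien-1-one (dienylketene) | CCCCCCCCCCCCCCCCCCCCC(=C=O)/C(OC(C)C)=C(O)\C=C/OC | intermediate
12 | 4-hydroxy-2-icosyl-3-isopropoxy-6-methoxycyclohexa-2,4-dien-1-one (racemic) | CCCCCCCCCCCCCCCCCCCCC1=C(OC(C)C)C(O)=CC(OC)C1=O | intermediate
13 | 3-icosyl-2-isopropoxy-5-methoxybenzene-1,4-diol | CCCCCCCCCCCCCCCCCCCCc1c(OC(C)C)c(O)cc(OC)c1O | intermediate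
14 | 3-icosyl-2-isopropoxy-5-methoxycyclohexa-2,5-diene-1,4-dione | CCCCCCCCCCCCCCCCCCCCC1=C(OC(C)C)C(=O)C=C(OC)C1=O | intermediate
15 | irisoquin D, 2-hydroxy-3-icosyl-5-methoxycyclohexa-2,5-diene-1,4-dione | CCCCCCCCCCCCCCCCCCCCC1=C(O)C(=O)C=C(OC)C1=O | target

## Step count and least certain steps

Total steps: 5. Longest linear sequence: 4 (steps 1, 3, 4, 5); step 2 is a one-step side branch.

**Step 4 (key step).** Two processes may interfere.
- The methoxy group sits on the inside (Z) of the closing terminus and polarises the alkene away from the carbon that must bond to the ketene, so the 6π closure may be slower than in the parent alkenyl series. Because ring opening is reversible, a slow closure gives time for two leaks: the minor inward rotation of the hydroxyl group followed by lactonisation of the ketene, and intermolecular trapping of the ketene by hydroxyl groups.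
- In 12, expulsion of methanol, pushed by the C1 enol, may compete with enolisation and erase the C5 oxygen.

The fallback sets out from 5 and moves the introduction of the methoxy group behind the ring expansion. Vinylmagnesium bromide adds to the same carbonyl of 5 to give 4-ethenyl-4-hydroxy-2-icosyl-3-isopropoxycyclobut-2-en-1-one F1. Thermolysis and Ag2O oxidation, the parent case with an unsubstituted closing terminus, should give 3-icosyl-2-isopropoxy-1,4-benzoquinone F2. Methanol with ZnCl2 under air should then add in conjugate fashion at C5. C5 is the β-position of the C1 carbonyl, which the C2 alkoxy group does not deactivate, whereas the C4 carbonyl is a vinylogous ester. The adduct is 13, which is reoxidised, so the fallback comes back to the route at 14.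

**Step 3.** Three processes may interfere.
- Dehydrobromination of 8 by n-BuLi (its C–H and C–Br bonds are anti), or β-elimination from any E-configured organolithium, would generate acetylides that also add to 5.
- 5 may be poorly soluble in the cold medium.
- The enol ether carbinol may suffer acid-induced allylic transposition and hydrolysis on work-up or on silica.

The fallback sets out from 5. Lithium methoxyacetylide F3 cannot β-eliminate and is made in the flask from chloroacetaldehyde dimethyl acetal and three equivalents of LiNEt2. It adds to give 4-hydroxy-2-icosyl-3-isopropoxy-4-(methoxyethynyl)cyclobut-2-en-1-one F4. Semihydrogenation over Lindlar catalyst with quinoline delivers the Z enol ether, so the fallback comes back at 10.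

**Step 5.** Loss of the methyl group along with the isopropyl group, or exchange of the C5 methoxy group by chloride through addition–elimination on the Lewis-acid-activated quinone, may erode the selectivity.

The fallback moves the dealkylation to the arene oxidation level, where selective removal of isopropyl in the presence of methyl aryl ethers is well precedented. It sets out from 13, obtained by leaving out the Ag2O treatment in step 4. Excess BCl3 gives 3-icosyl-5-methoxybenzene-1,2,4-triol F5. As a hydroxyhydroquinone, F5 should be oxidised by air or Ag2O, and the fallback comes back at 15.

**Step 1.** Homocoupling may occur while the long-chain Grignard reagent forms. The reagent may also precipitate at low temperature, which would lead to incomplete addition and, on warming, to a second addition.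

The fallback sets out from 2 and replaces the sp3 organometal by an acetylide. Commercial 1-icosyne and n-BuLi give lithium icos-1-yn-1-ide F6. This adds to 2 to give 4-hydroxy-4-(icos-1-yn-1-yl)-2,3-diisopropoxycyclobut-2-en-1-one F7. The same acid treatment gives 3-(icos-1-yn-1-yl)-4-isopropoxycyclobut-3-ene-1,2-dione F8. Hydrogenation of the triple bond over Pd/C should leave the tetrasubstituted push–pull ring alkene untouched, and the fallback comes back at 5.

## Further compounds

F1 | step 4 | 4-ethenyl-4-hydroxy-2-icosyl-3-isopropoxycyclobut-2-en-1-one (racemic) | CCCCCCCCCCCCCCCCCCCCC1=C(OC(C)C)C(O)(C=C)C1=O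
F2 | step 4 | 3-icosyl-2-isopropoxy-1,4-benzoquinone | CCCCCCCCCCCCCCCCCCCCC1=C(OC(C)C)C(=O)C=CC1=O
F3 | step 3 | lithium methoxyacetylide | [Li]C#COC
F4 | step 3 | 4-hydroxy-2-icosyl-3-isopropoxy-4-(methoxyethynyl)cyclobut-2-en-1-one (racemic) | CCCCCCCCCCCCCCCCCCCCC1=C(OC(C)C)C(O)(C#COC)C1=O
F5 | step 5 | 3-icosyl-5-methoxybenzene-1,2,4-triol | CCCCCCCCCCCCCCCCCCCCc1c(O)c(O)cc(OC)c1O
F6 | step 1 | lithium icos-1-yn-1-ide | CCCCCCCCCCCCCCCCCCC#C[Li]
F7 | step 1 | 4-hydroxy-4-(icos-1-yn-1-yl)-2,3-diisopropoxycyclobut-2-en-1-one (racemic) | CCCCCCCCCCCCCCCCCCC#CC1(O)C(OC(C)C)=C(OC(C)C)C1=O
F8 | step 1 | 3-(icos-1-yn-1-yl)-4-isopropoxycyclobut-3-ene-1,2-dione | CCCCCCCCCCCCCCCCCCC#CC1=C(OC(C)C)C(=O)C1=O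
A1 | alternative 1 | 1,2,4,5-tetramethoxybenzene | COc1cc(OC)c(OC)cc1OC
A2 | alternative 1 | 3-icosyl-1,2,4,5-tetramethoxybenzene | CCCCCCCCCCCCCCCCCCCCc1c(OC)c(OC)cc(OC)c1OC
A3 | alternative 1 | 3-icosyl-2,5-dimethoxy-1,4-benzoquinone | CCCCCCCCCCCCCCCCCCCCC1=C(OC)C(=O)C=C(OC)C1=O
A4 | alternative 2 | 2,5-dihydroxy-1,4-benzoquinone | OC1=CC(=O)C(O)=CC1=O
A5 | alternative 2 | icosanal | CCCCCCCCCCCCCCCCCCCC=O
A6 | alternative 2 | 2,5-dihydroxy-3-icosyl-1,4-benzoquinone | CCCCCCCCCCCCCCCCCCCCC1=C(O)C(=O)C=C(O)C1=O
A7 | alternative 3 | 3-icosyl-5-methoxyphenol | CCCCCCCCCCCCCCCCCCCCc1cc(O)cc(OC)c1
A8 | alternative 3 | 2-icosyl-6-methoxy-1,4-benzoquinone | CCCCCCCCCCCCCCCCCCCCC1=CC(=O)C=C(OC)C1=O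
A9 | alternative 3 | 1-icosyl-3-methoxy-7-oxabicyclo[4.1.0]hept-3-ene-2,5-dione (racemic) | CCCCCCCCCCCCCCCCCCCCC12OC1C(=O)C=C(OC)C2=O
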